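Picture a closed, stirred vessel at constant temperature, charged with substrate, reagent and a little capture agent. Reagent adds to the substrate once to give mono adduct, then again to give double product.

| flask | substrate | reagent | capture agent | remark | time |
|---|---|---|---|---|---|
| south | 0.30 M | 0.73 equiv | 0.015 M | run made earlier |  |
| south-east | 0.30 M | 2.8 equiv | 0.015 M | run made earlier |  |
| violet | 0.30 M | 4.00 equiv | 0.0150 M |  | 10 min |
| grey | 0.30 M | 1.00 equiv | 0.0150 M |  | 10 min |

| run | time / min | mono adduct / % | double product / % |
|---|---|---|---|
| south | 0.417 | 22.3 | 2.1 |
| south | 0.667 | 26.6 | 2.8 |
| south | 1.00 | 30.0 | 7.8 |
| south | 1.33 | 32.2 | 9.7 |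
| south | 2.00 | 33.2 | 13.3 |
| south | 3.00 | 34.9 | 16.5 |
| south | 5.00 | 36.5 | 15.7 |
| south-east | 0.417 | 38.3 | 24.2 |
| south-east | 0.667 | 36.8 | 40.3 |
| south-east | 1.00 | 29.0 | 55.8 |
| south-east | 1.33 | 24.0 | 65.4 |
| south-east | 2.00 | 13.9 | 79.2 |
| south-east | 3.00 | 6.7 | 88.0 |
| south-east | 5.00 | 0 | 93.7 |

(each reading ± 1 percentage point)

- what was read earlier has a scatter of 1 percentage point, one standard deviation

1. which of these holds the largest part of the substrate at the end of violet (mono adduct / substrate / double product)
2. which of these holds the largest part of the substrate at the end of grey (mono adduct / substrate / double product)
3. how much mono adduct is there at the end of grey, in percent of the substrate charged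

Here is the ledger I would keep, counting turnovers:

- A mono adduct carries one reagent and a double product carries two. Grey charges 1.00 equiv, less than two per substrate, so reagent is the limiting reagent there.
- The first entry is a toll. In south-east at 3.00 min, mono adduct plus double product reads 94.7 %, so 5.30 % of the substrate is missing, close to the capture charge of 5.00 % of the substrate.
- The second entry is the turnover budget, meaning the reagent equivalents minus the capture agent equivalents, which for grey is 95.0 % of the substrate charged.
- You can test this on south, whose budget is 68.0 %. There, c(mono adduct) plus 2 c(double product) reads 67.9 % at 3.00 min and 67.9 % at 5.00 min. Each count carries a scatter of about 2.2 percentage points, so these readings agree with the budget but do not show that the count has stopped rising.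
- Grey runs for 10 min, longer than the last south reading. If you take grey's budget as spent by then, its substrate entries also sum to the budget, so c(substrate) should equal c(double product). How the rest divides, the ledger doesn't tell you.
- Violet charges 4.00 equiv, more than two per substrate, so its books should end in double product.

The forecast starts from the same books: “The mass balance shows what the capture agent does.” It names double product for violet and mono adduct for grey, with 39 % of mono adduct.

Violet ends with 96.1 % of double product. Grey ends with 37.4 % of mono adduct, more than its substrate or double product, and its count comes to 94.9 %.

    substrate + reagent → mono adduct (k = 0.0630 /M/s)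
    reagent + mono adduct → double product (k = 0.0510 /M/s)
    mono adduct + capture agent → trapped intermediate (k = 0.220 /M/s)

The toll is thus mono adduct taken up as trapped intermediate, one reagent already spent on each. The neighbour flask is grey with 0.060 M of capture agent, which is 0.200 equiv, so its budget falls to 80.0 %. It ends with 28.2 % of mono adduct and 25.8 % of double product, a count of 79.8 %. Its substrate stands at 26.0 %, and its trapped intermediate at 20.0 %.

The data are simulated on assumed constants, noise included.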